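**Plan**

- The target is a 3',6''-linked biflavone. Unit 1 is the 5-hydroxy-7-methoxyflavone whose ring B carries, at C3', C6 of unit 2, which is acacetin.
- Enabling feature: in ring A of unit 1, O1 (on C8a) and the 5-OH (on C5) both sit ortho to C4a, the carbon that bears the C4 acyl carbon, and ring A is symmetric about the C4a–C7 axis. Both oxygens can therefore be drawn as the two equivalent fluorines of a 2,6-difluoro-4-methoxybenzoyl group.
- Retrosynthetic cuts, in order: the three O–benzyl bonds; C5–O of unit 1 (back to C5–F); O1–C8a of unit 1 (back to a 1,3-diketone); C3–C4 of unit 1 (ketone enolate plus aroyl chloride); the C3'–C6'' biaryl bond (Suzuki coupling); C6–I and two O–benzyl bonds on acacetin.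
- Forward: rings A, C and B of unit 2 are bought as acacetin. Ring B of unit 1 is attached by cross-coupling, and ring A of unit 1 arrives as the difluoroaroyl chloride. Ring C of unit 1 is the only ring built, by fluoride displacement in step 7; the second fluoride is then exchanged for oxygen and the benzyl groups are removed.
- Stereochemistry: the target has no stereocentre, so nothing has to be set.

Key step: step 7

Assumption: the target SMILES leaves the C3'–C6'' axis undefined, so the axis is not controlled; compounds 1, 5 and 7 are taken to be catalogue chemicals.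

**Route**

Step 1
Reactants: 1 acacetin (5,7-dihydroxy-2-(4-methoxyphenyl)-4H-chromen-4-one)
Product: 2 7-(benzyloxy)-5-hydroxy-2-(4-methoxyphenyl)-4H-chromen-4-one
Conditions: BnBr, K2CO3, acetone, reflux
Reagents that add atoms: benzyl bromide, BrCc1ccccc1
Why: Williamson etherification; the 7-OH is the most acidic and least hindered phenol, whereas the 5-OH is held in a hydrogen bond to the C4 carbonyl and should not be alkylated by one equivalent of bromide under these mild conditions.

Step 2
Reactants: 2 7-(benzyloxy)-5-hydroxy-2-(4-methoxyphenyl)-4H-chromen-4-one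
Product: 3 7-(benzyloxy)-5-hydroxy-6-iodo-2-(4-methoxyphenyl)-4H-chromen-4-one
Conditions: BnMe3N·ICl2, CaCO3, CH2Cl2/MeOH, rt
Reagents that add atoms: benzyltrimethylammonium dichloroiodate, C[N+](C)(C)Cc1ccccc1.Cl[I-]Cl
Why: Electrophilic aromatic iodination; with the 5-OH free and the 7-oxygen etherified, the dichloroiodate reagent should iodinate ring A at C6, ortho to the phenol, in preference to C8, while CaCO3 takes up the HCl formed.

Step 3
Reactants: 3 7-(benzyloxy)-5-hydroxy-6-iodo-2-(4-methoxyphenyl)-4H-chromen-4-one
Product: 4 5,7-bis(benzyloxy)-6-iodo-2-(4-methoxyphenyl)-4H-chromen-4-one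
Conditions: BnBr, K2CO3, n-Bu4NI (cat.), DMF, 70 °C
Reagents that add atoms: benzyl bromide, BrCc1ccccc1
Why: Williamson etherification under more forcing conditions (dipolar solvent, heat, in situ benzyl iodide) should break the chelate and alkylate the hindered 5-OH, the aryl iodide and the pyranone being inert to K2CO3.

Step 4
Reactants: 4 5,7-bis(benzyloxy)-6-iodo-2-(4-methoxyphenyl)-4H-chromen-4-one; 5 (5-acetyl-2-methoxyphenyl)boronic acid
Product: 6 6-(5-acetyl-2-methoxyphenyl)-5,7-bis(benzyloxy)-2-(4-methoxyphenyl)-4H-chromen-4-one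
Conditions: Pd(OAc)2 (cat.), SPhos, K3PO4, PhMe/H2O, 100 °C
Reagents that add atoms: none
Why: Suzuki–Miyaura coupling; the electron-rich biaryl phosphine on zerovalent palladium (formed in situ from palladium diacetate) should promote oxidative addition into the doubly ortho-substituted C–I bond and reductive elimination to the tri-ortho-substituted biaryl, and the ketone, benzyl ethers and pyranone tolerate aqueous K3PO4.

Step 5
Reactants: 7 2,6-difluoro-4-methoxybenzoic acid
Product: 8 2,6-difluoro-4-methoxybenzoyl chloride
Conditions: (COCl)2, DMF (cat.), CH2Cl2, 0 °C to rt; evaporate, use crude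
Reagents that add atoms: oxalyl chloride, ClC(=O)C(=O)Cl
Why: Acid chloride formation through the chloroiminium species generated from oxalyl chloride and catalytic DMF, which leaves the aryl fluorides and the methyl ether untouched.

Step 6
Reactants: 6 6-(5-acetyl-2-methoxyphenyl)-5,7-bis(benzyloxy)-2-(4-methoxyphenyl)-4H-chromen-4-one; 8 2,6-difluoro-4-methoxybenzoyl chloride
Product: 10 1-(2,6-difluoro-4-methoxyphenyl)-3-{3-[5,7-bis(benzyloxy)-2-(4-methoxyphenyl)-4-oxo-4H-chromen-6-yl]-4-methoxyphenyl}propane-1,3-dione, via lithium enolate 9 (not isolated)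
Conditions: LiN(SiMe3)2 (2.2 equiv), THF, −78 °C; then 8, −78 to 0 °C; 1 M HCl
Reagents that add atoms: none
Why: C-acylation of a methyl ketone lithium enolate by an aroyl chloride (crossed Claisen-type condensation); the second equivalent of base should convert the more acidic 1,3-diketone into its lithium chelate as it forms, which drives the reaction and shields the product from a second acylation, and at −78 °C the amide base leaves the pyranone alone.

Step 7
Reactants: 10 1-(2,6-difluoro-4-methoxyphenyl)-3-{3-[5,7-bis(benzyloxy)-2-(4-methoxyphenyl)-4-oxo-4H-chromen-6-yl]-4-methoxyphenyl}propane-1,3-dione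
Product: 11 5,7-bis(benzyloxy)-6-[5-(5-fluoro-7-methoxy-4-oxo-4H-chromen-2-yl)-2-methoxyphenyl]-2-(4-methoxyphenyl)-4H-chromen-4-one
Conditions: K2CO3, DMF, 80 °C
Reagents that add atoms: none
Why: K2CO3 deprotonates the 1,3-diketone, and the enolate oxygen on the carbon bearing ring B adds to one fluorine-bearing carbon ortho to the aroyl carbonyl, giving a Meisenheimer anion stabilised by that carbonyl, which then expels fluoride (addition–elimination). The closest known reaction type is the base-mediated cyclisation of 1-(2-fluorophenyl)-1,3-diketones to chromones and flavones, the oxygen counterpart of the quinolone cycloaracylation. Ring C of unit 1 closes as a six-membered ring through O1–C8a, formally a 6-endo-trig oxa-Michael addition–elimination on the C4a=C8a bond conjugated to C4=O, a geometry the planar enolate already holds. No stereocentre is formed. The step needs attack through oxygen and only one ring closure: the central carbon and the proximal oxygen could only form four-membered rings, the two fluorines are equivalent by the symmetry of the difluoroaryl ring so either gives the same product, and once O1 is in place no internal nucleophile can reach the second fluoride. The benzyl ethers, the methyl ethers and the pyranone of unit 2 should be inert to K2CO3 in DMF.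

Step 8
Reactants: 11 5,7-bis(benzyloxy)-6-[5-(5-fluoro-7-methoxy-4-oxo-4H-chromen-2-yl)-2-methoxyphenyl]-2-(4-methoxyphenyl)-4H-chromen-4-one
Product: 12 5,7-bis(benzyloxy)-6-{5-[5-(benzyloxy)-7-methoxy-4-oxo-4H-chromen-2-yl]-2-methoxyphenyl}-2-(4-methoxyphenyl)-4H-chromen-4-one
Conditions: BnOH, NaH, THF/DMF, 0 to 50 °C
Reagents that add atoms: benzyl alcohol, OCc1ccccc1
Why: Intermolecular nucleophilic aromatic substitution; the remaining fluoride is peri to the C4 carbonyl, which stabilises the Meisenheimer anion, fluoride is by far the best leaving group present, and any exchange by benzyloxide at the other carbonyl-activated alkoxy position (the 5-benzyloxy group of unit 2) is degenerate.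

Step 9
Reactants: 12 5,7-bis(benzyloxy)-6-{5-[5-(benzyloxy)-7-methoxy-4-oxo-4H-chromen-2-yl]-2-methoxyphenyl}-2-(4-methoxyphenyl)-4H-chromen-4-one
Product: 13 5,7-dihydroxy-6-[5-(5-hydroxy-7-methoxy-4-oxo-4H-chromen-2-yl)-2-methoxyphenyl]-2-(4-methoxyphenyl)-4H-chromen-4-one (target)
Conditions: BCl3, C6HMe5, CH2Cl2, −78 °C; then H2O
Reagents that add atoms: none
Why: Lewis acid cleavage of aryl benzyl ethers with BCl3 and pentamethylbenzene as a non-basic benzyl cation trap; at −78 °C the three benzyl ethers (two of them peri to a carbonyl and especially labile) should be cleaved while the three unchelated aryl methyl ethers stay, and the trap prevents C-benzylation of the electron-rich rings.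

**Compound list**

1 | acacetin, 5,7-dihydroxy-2-(4-methoxyphenyl)-4H-chromen-4-one | COc1ccc(-c2cc(=O)c3c(O)cc(O)cc3o2)cc1 | starting material
2 | 7-(benzyloxy)-5-hydroxy-2-(4-methoxyphenyl)-4H-chromen-4-one | COc1ccc(-c2cc(=O)c3c(O)cc(OCc4ccccc4)cc3o2)cc1 | intermediate
3 | 7-(benzyloxy)-5-hydroxy-6-iodo-2-(4-methoxyphenyl)-4H-chromen-4-one | COc1ccc(-c2cc(=O)c3c(O)c(I)c(OCc4ccccc4)cc3o2)cc1 | intermediate
4 | 5,7-bis(benzyloxy)-6-iodo-2-(4-methoxyphenyl)-4H-chromen-4-one | COc1ccc(-c2cc(=O)c3c(OCc4ccccc4)c(I)c(OCc4ccccc4)cc3o2)cc1 | intermediate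
5 | (5-acetyl-2-methoxyphenyl)boronic acid | CC(=O)c1ccc(OC)c(B(O)O)c1 | starting material
6 | 6-(5-acetyl-2-methoxyphenyl)-5,7-bis(benzyloxy)-2-(4-methoxyphenyl)-4H-chromen-4-one | COc1ccc(-c2cc(=O)c3c(OCc4ccccc4)c(-c4cc(C(C)=O)ccc4OC)c(OCc4ccccc4)cc3o2)cc1 | intermediate
7 | 2,6-difluoro-4-methoxybenzoic acid | COc1cc(F)c(C(=O)O)c(F)c1 | starting material
8 | 2,6-difluoro-4-methoxybenzoyl chloride | COc1cc(F)c(C(=O)Cl)c(F)c1 | intermediate
9 | lithium enolate of ketone 6 (not isolated) | [Li+].[O-]C(=C)c1ccc(OC)c(-c2c(OCc3ccccc3)cc3oc(-c4ccc(OC)cc4)cc(=O)c3c2OCc2ccccc2)c1 | intermediate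
10 | 1-(2,6-difluoro-4-methoxyphenyl)-3-{3-[5,7-bis(benzyloxy)-2-(4-methoxyphenyl)-4-oxo-4H-chromen-6-yl]-4-methoxyphenyl}propane-1,3-dione | COc1cc(F)c(C(=O)CC(=O)c2ccc(OC)c(-c3c(OCc4ccccc4)cc5oc(-c6ccc(OC)cc6)cc(=O)c5c3OCc3ccccc3)c2)c(F)c1 | intermediate
11 | 5,7-bis(benzyloxy)-6-[5-(5-fluoro-7-methoxy-4-oxo-4H-chromen-2-yl)-2-methoxyphenyl]-2-(4-methoxyphenyl)-4H-chromen-4-one | COc1ccc(-c2cc(=O)c3c(OCc4ccccc4)c(-c5cc(-c6cc(=O)c7c(F)cc(OC)cc7o6)ccc5OC)c(OCc5ccccc5)cc3o2)cc1 | intermediate
12 | 5,7-bis(benzyloxy)-6-{5-[5-(benzyloxy)-7-methoxy-4-oxo-4H-chromen-2-yl]-2-methoxyphenyl}-2-(4-methoxyphenyl)-4H-chromen-4-one | COc1ccc(-c2cc(=O)c3c(OCc4ccccc4)c(-c5cc(-c6cc(=O)c7c(OCc8ccccc8)cc(OC)cc7o6)ccc5OC)c(OCc5ccccc5)cc3o2)cc1 | intermediate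
13 | 5,7-dihydroxy-6-[5-(5-hydroxy-7-methoxy-4-oxo-4H-chromen-2-yl)-2-methoxyphenyl]-2-(4-methoxyphenyl)-4H-chromen-4-one | COc1ccc(-c2cc(=O)c3c(O)c(-c4cc(-c5cc(=O)c6c(O)cc(OC)cc6o5)ccc4OC)c(O)cc3o2)cc1 | target

**Count**

Total steps: 9. Longest linear sequence: 8 steps (steps 1–4 and 6–9); step 5 is a one-step side branch.

**Steps most likely to fail**

Step 8. Displacement of the C5 fluoride may be slow, because the ring oxygen and the 7-methoxy group push electron density onto the positions that must carry the negative charge. At the temperature then needed, benzyloxide may add to C2 of either pyranone and open it. The fallback spends the alkoxide on a small, robust arene before the ring closure. It sets out from acid 7. Sodium benzyloxide in excess (BnOH, NaH, DMSO, about 90 °C) should replace one of the two equivalent fluorides to give 2-(benzyloxy)-6-fluoro-4-methoxybenzoic acid F1; the second fluoride should stay because the ring has become more electron-rich. Oxalyl chloride with catalytic DMF would convert this into 2-(benzyloxy)-6-fluoro-4-methoxybenzoyl chloride F2. This chloride would acylate lithium enolate 9 (made from ketone 6 as in step 6) to give 1-[2-(benzyloxy)-6-fluoro-4-methoxyphenyl]-3-{3-[5,7-bis(benzyloxy)-2-(4-methoxyphenyl)-4-oxo-4H-chromen-6-yl]-4-methoxyphenyl}propane-1,3-dione F3. The same carbonate-mediated closure (K2CO3, or Cs2CO3 in DMF at about 100 °C if that is too slow) would displace the only fluoride and give tribenzyl ether 12 directly, where the route is rejoined before step 9. The O1–C8a bond is still made by fluoride displacement.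

Step 4. Transmetalation and reductive elimination at a palladium centre flanked by two benzyloxy groups may be slow, so loss of boron from the ortho-methoxy boronic acid and reduction of the C–I bond may outrun the coupling. The fallback changes the organometallic partner and sets out from iodide 4. Commercial 1-(3-bromo-4-methoxyphenyl)ethanone would be stannylated with (Bu3Sn)2 and Pd(PPh3)4 in refluxing toluene to give 1-[4-methoxy-3-(tributylstannyl)phenyl]ethan-1-one F4. A Stille coupling of this stannane with 4, promoted by CuI and CsF (Pd(PPh3)4, DMF, 50 °C), should give ketone 6, where the route is rejoined. The stannane does not lose its metal to water, and the copper–fluoride promotion is suited to hindered partners.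

Step 6. O-acylation of the enolate, a second acylation of the diketonate, and proton transfer from product to unreacted enolate may compete with the desired C-acylation. The fallback makes the C3–C4 bond at the alcohol oxidation level and sets out from ketone 6. Its lithium enolate 9 would be added at −78 °C to commercial 2,6-difluoro-4-methoxybenzaldehyde, an aldol addition that can only give a C–C bond. The product would be racemic 3-(2,6-difluoro-4-methoxyphenyl)-3-hydroxy-1-{3-[5,7-bis(benzyloxy)-2-(4-methoxyphenyl)-4-oxo-4H-chromen-6-yl]-4-methoxyphenyl}propan-1-one F5. Oxidation of this β-hydroxy ketone with Dess–Martin periodinane in CH2Cl2 would remove the stereocentre and give diketone 10, where the route is rejoined before the key step.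

**Further compounds**

F1 | step 8 | 2-(benzyloxy)-6-fluoro-4-methoxybenzoic acid | COc1cc(F)c(C(=O)O)c(OCc2ccccc2)c1
F2 | step 8 | 2-(benzyloxy)-6-fluoro-4-methoxybenzoyl chloride | COc1cc(F)c(C(=O)Cl)c(OCc2ccccc2)c1
F3 | step 8 | 1-[2-(benzyloxy)-6-fluoro-4-methoxyphenyl]-3-{3-[5,7-bis(benzyloxy)-2-(4-methoxyphenyl)-4-oxo-4H-chromen-6-yl]-4-methoxyphenyl}propane-1,3-dione | COc1cc(F)c(C(=O)CC(=O)c2ccc(OC)c(-c3c(OCc4ccccc4)cc5oc(-c6ccc(OC)cc6)cc(=O)c5c3OCc3ccccc3)c2)c(OCc2ccccc2)c1
F4 | step 4 | 1-[4-methoxy-3-(tributylstannyl)phenyl]ethan-1-one | CCCC[Sn](CCCC)(CCCC)c1cc(C(C)=O)ccc1OC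
F5 | step 6 | 3-(2,6-difluoro-4-methoxyphenyl)-3-hydroxy-1-{3-[5,7-bis(benzyloxy)-2-(4-methoxyphenyl)-4-oxo-4H-chromen-6-yl]-4-methoxyphenyl}propan-1-one (racemic) | COc1cc(F)c(C(O)CC(=O)c2ccc(OC)c(-c3c(OCc4ccccc4)cc5oc(-c6ccc(OC)cc6)cc(=O)c5c3OCc3ccccc3)c2)c(F)c1
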